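## Analysis of the target

The target is a flavan-3-ol ester. Ring A (C4a, C5, C6, C7, C8, C8a) carries hydroxyls at C5 and C7 and the ring oxygen O1 at C8a. Ring C (O1, C2, C3, C4, C4a, C8a) carries the 3,5-dihydroxy-4-methoxyphenyl ring B at C2 and an (E)-feruloyl ester on the C3 oxygen. There are two stereocentres, C2 and C3, both R, with the aryl and acyloxy groups cis on ring C; this is the less stable relative arrangement and cannot be reached by equilibration. The sensitive parts are the electron-rich phenols, the benzylic C2–O1 ether (ionisation under acid) and the cinnamate, which would not survive hydrogenolysis, hydride or strong nucleophiles; the aryl methyl ethers rule out a Lewis-acid dealkylation at the end. The difficulty lies in telling the oxygens apart (one ester site, one methyl ether, four phenols and O1 on the flavan), in setting the cis-2,3 relation with absolute control, and in using only phenol protecting groups that come off in the presence of the cinnamate. The strategy rests on ring A: its three oxygens are mutually meta (C5, C7, C8a) and its only carbon substituent, C4, sits on C4a between two of them. A vinylketene–ynol ether benzannulation gives exactly this pattern, with the three oxygens coming from three different atoms (ketene carbonyl, ynol ether oxygen, enol ether oxygen of the cyclobutenone), so they are differently masked from the moment the ring exists. Because the C4–C3–C2 chain rides on the alkyne, both stereocentres can be set on an open chain before ring A is made.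

## Retrosynthetic reasoning

**33 ⇐ 32.** The last operation removes only silyl groups. All five phenols (four on the flavan, one on the ferulate) are silyl ethers in 32, so a buffered fluoride source frees them without touching the ester or the alkene. Benzyl ethers cannot be present at this stage because hydrogenolysis would saturate the cinnamate.

**32 ⇐ 28 + 31.** The acyl–oxygen bond at C3 is cut. 28 has one free hydroxyl, the axial secondary alcohol at C3; 31 is ferulic acid 29 with its phenol masked. Cutting here keeps the cinnamate out of every earlier step. The forward reaction has to acylate a hindered alcohol.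

**28 ⇐ 27 ⇐ 26.** This is a change of protecting groups. 26 has benzyl ethers on the C3 oxygen, on C7–O and on both ring B phenols, and a TIPS ether on C5–O. Hydrogenolysis gives 27; silylation of its three phenols, but not of the hindered C3 alcohol, gives 28. Putting benzyl on the C3 oxygen means that this oxygen is unveiled together with the phenols and needs no deprotection step of its own.

**26 ⇐ 25 ⇐ 24.** The O1–C2 bond is cut. In 25 the phenol at C8a is the only free phenol and C2 is a benzylic carbinol, so a Mitsunobu etherification can close ring C. It inverts C2, so 25 must be 2S (C2 epimeric to the target, the two chain oxygens anti). 25 comes from 24 by removing the TES ether on the C2 oxygen.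

**24 ⇐ 17 + 19 (key disconnection).** Ring A is taken apart. C8a–C4a and C5–C6 are cut between the two components; C8–C8a is a bond that cyclobutenone 19 gives up on ring opening and makes again on ring closure. Siloxyalkyne 17 supplies C4a, C5 with its silyloxy group, and the whole C4–C3–C2–ring B chain. 19 supplies C8a (as its carbonyl), C6, C7 with its benzyloxy group, and C8. This is the one disconnection of ring A in which the oxygen ortho to the side chain appears as the only free phenol. The forward reaction has to form the ring without touching C2 and C3.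

**17 ⇐ 14 ⇐ 13 ⇐ 12 ⇐ 10.** The ynol ether oxygen is put on terminal alkyne 14 by oxidation of its acetylide and O-silylation. This avoids an ester-homologation route whose substrate would be a β-alkoxy ester open to elimination. 14 comes from aldehyde 13 by one-carbon homologation (the new carbon becomes C5, the aldehyde carbon C4a). 13 comes from alkene 10 by anti-Markovnikov hydration to 12 and oxidation.

**10 ⇐ 9 ⇐ 4 + 7.** The C2–C3 bond is cut, and with it both stereocentres. Addition of the (E)-γ-benzyloxyallylboronate 7 to aldehyde 4 through a chair transition state gives the anti relation; a chiral acid catalyst gives the absolute sense. The γ-oxygen substituent of 7 is already the benzyl ether wanted on C3. The (E)-reagent is required here, since the more common (Z)-γ-alkoxyallyl reagents give the syn isomer.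

**Feeder lines.** 4 ⇐ 3 ⇐ 2 ⇐ 1 (benzylation, reduction, oxidation); 7 ⇐ 6 ⇐ 5 (hydroboration, double-bond shift); 19 ⇐ 18 (exchange of the enol ether alkyl group); 31 ⇐ 29 (phenol silylation).

## Alternatives that were turned down

**Alternative 1: closing C4–C4a by arene attack on an epoxide.** The disconnection is C4–C4a. Ring A is kept intact as the bis-silylated aryl ether A2, in which O1–C2 already exists and C3–C4 is a terminal epoxide. In the forward step a Lewis acid or a strongly hydrogen-bond-donating fluorinated alcohol activates the epoxide, and the ring A carbon ortho to the ether oxygen attacks C4 in a 6-endo Friedel–Crafts closure. This releases the C3 hydroxyl and gives A1, the tetra-silylated flavan-3-ol with free 3-OH.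
- For: ring A is bought rather than built, the stereocentres are set before the closure and are not touched by it, and A1 is two steps from the target, as 28 is in the chosen route.
- Against: A2 is a benzylic aryl ether whose C2–O bond is activated on both sides (electron-rich ring B on carbon, a phenoxide as leaving group), and it must survive the very acid that opens the epoxide. Ionisation there would scramble C2 or fragment the molecule. The arene can also attack the internal epoxide carbon and give a five-membered ring; the only bias toward C4 is the inductive effect of the C2 oxygen.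
- Comparison: this alternative is clearly stronger in step count and needs no benzyl-to-silyl exchange. The chosen strategy offers in its place a C4–C4a bond that is never made by electrophilic substitution (it exists in alkyne 14 before ring A does), so there is no question of ring size and no acid on a benzylic aryl ether.

**Alternative 2: aryne plus cinnamaldehyde to the flav-3-ene.** The disconnection is C4a–C4 and C8a–O1, with O1–C2 closed in the same cascade. A fluoride source releases the aryne from silyl triflate A4; the aryne adds across the C=O of aldehyde A5; the benzoxete opens to an ortho-quinone methide, which closes by oxa-6π electrocyclisation to the racemic 2H-chromene A3.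
- For: three bonds and ring C form in one operation from two simple pieces, and the regiochemistry of the aryne addition is favourable, since oxygen adds to the aryne carbon remote from the flanking benzyloxy group.
- Against: A3 is racemic and the thermal cascade offers no handle for enantiocontrol. A3 also lacks the C3 oxygen. Hydroboration–oxidation of C3=C4 would add anti to the C2 aryl group and give the 2,3-trans alcohol, so the cis isomer needs an oxidation and a bulky-hydride reduction on top, plus a resolution.
- Comparison: this alternative is stronger in convergence and reaches the tricyclic skeleton faster. The chosen strategy offers both stereocentres from one catalytic asymmetric step (9) before the key step, which cannot disturb them.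

**Alternative 3: ortho-quinone methide cycloaddition with a (Z)-styrylboronate.** The disconnection is C4–C3 and O1–C2. Salicyl alcohol A7 is dehydrated by a chiral phosphoric acid to the ring A ortho-quinone methide, which adds the (Z)-alkenylboronate A8 to give the cis 3-boryl chroman A6. Oxidation of C–B with retention would then give the C3 alcohol.
- For: two bonds and both stereocentres form in one convergent step, and boron is a masked hydroxyl that can be unveiled in the presence of benzyl ethers.
- Against: the quinone methide is an electron-poor heterodiene and needs an electron-rich partner. In A8 the carbon that must attack C4 carries the electron-withdrawing boryl group, so the reaction, if it goes, should be stepwise through a benzylic cation at C2. That cation can rotate before O1 closes and drain the cis geometry toward the more stable trans product. Facial control by the acid on an alkene with no hydrogen-bond acceptor is also unproven, and A8 needs a Z-selective synthesis.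
- Comparison: if it worked it would be the shortest enantioselective route, and it is stronger on step count and convergence. The chosen strategy offers a key step of an established reaction class in which no stereochemistry has to be created.

Key step: step 13

Assumption: the (R)-configured phosphoric acid of step 6 is taken to deliver the allyl group to the Re face of aldehyde 4, as it does with benzaldehydes in allyl- and crotylborations; the mirror-image acid would be used if the first batch showed the opposite sense.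

## Route

Step 1
Reactants: 1 methyl 3,5-dihydroxy-4-methoxybenzoate
Product: 2 methyl 3,5-bis(benzyloxy)-4-methoxybenzoate
Conditions: BnBr, K2CO3, DMF, 60 °C
Reagents that add atoms: benzyl bromide, BrCc1ccccc1
Why: Williamson ether synthesis; both phenols are alkylated, and the methyl ester and methyl ether are inert.

Step 2
Reactants: 2 methyl 3,5-bis(benzyloxy)-4-methoxybenzoate
Product: 3 [3,5-bis(benzyloxy)-4-methoxyphenyl]methanol
Conditions: LiAlH4, THF, 0 °C
Reagents that add atoms: none
Why: Hydride reduction of the aryl ester to the benzylic alcohol; the ethers are not affected.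

Step 3
Reactants: 3 [3,5-bis(benzyloxy)-4-methoxyphenyl]methanol
Product: 4 3,5-bis(benzyloxy)-4-methoxybenzaldehyde
Conditions: MnO2 (activated), CH2Cl2, rt
Reagents that add atoms: none
Why: MnO2 oxidises benzylic alcohols selectively to aldehydes and stops there.

Step 4
Reactants: 5 benzyl propargyl ether
Product: 6 (E)-2-[3-(benzyloxy)prop-1-en-1-yl]-4,4,5,5-tetramethyl-1,3,2-dioxaborolane
Conditions: HBpin, Cp2Zr(H)Cl (5 mol%), Et3N (10 mol%), neat, 60 °C
Reagents that add atoms: pinacolborane, CC1(C)OBOC1(C)C
Why: Zirconocene-hydride-catalysed syn hydroboration of a terminal alkyne puts boron on the terminal carbon and gives the (E)-alkenylboronate.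

Step 5
Reactants: 6 (E)-2-[3-(benzyloxy)prop-1-en-1-yl]-4,4,5,5-tetramethyl-1,3,2-dioxaborolane
Product: 7 (E)-2-[3-(benzyloxy)prop-2-en-1-yl]-4,4,5,5-tetramethyl-1,3,2-dioxaborolane
Conditions: [Ir(cod)(PPh2Me)2]PF6 (2 mol%, activated with H2, then Ar), THF, rt
Reagents that add atoms: none
Why: Transition-metal-hydride double-bond migration of the allyl ether type moves the alkene into conjugation with oxygen; with this cationic iridium catalyst it should give the (E)-enol ether, which is the (E)-γ-alkoxyallylboronate.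

Step 6
Reactants: 4 3,5-bis(benzyloxy)-4-methoxybenzaldehyde; 7 (E)-2-[3-(benzyloxy)prop-2-en-1-yl]-4,4,5,5-tetramethyl-1,3,2-dioxaborolane
Product: 9 (1S,2R)-2-(benzyloxy)-1-[3,5-bis(benzyloxy)-4-methoxyphenyl]but-3-en-1-ol, via pinacol borate 8 (not isolated)
Conditions: (R)-3,3'-bis(2,4,6-triisopropylphenyl)-1,1'-binaphthyl-2,2'-diyl hydrogen phosphate (5 mol%), 4 Å MS, toluene, −45 °C; aq. NaHCO3 work-up
Reagents that add atoms: none
Why: Chiral-phosphoric-acid-catalysed allylboration through a closed Zimmerman–Traxler chair; the (E)-geometry of 7 places the benzyloxy group equatorial and so sets the anti relation of the two oxygens, and the acid, hydrogen-bonded to a boronate oxygen and the formyl hydrogen, shields one face of the aldehyde and sets the absolute configuration (1S at the future C2, 2R at the future C3).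

Step 7
Reactants: 9 (1S,2R)-2-(benzyloxy)-1-[3,5-bis(benzyloxy)-4-methoxyphenyl]but-3-en-1-ol
Product: 10 {[(1S,2R)-2-(benzyloxy)-1-[3,5-bis(benzyloxy)-4-methoxyphenyl]but-3-en-1-yl]oxy}triethylsilane
Conditions: TESCl, imidazole, DMF, 0 °C → rt
Reagents that add atoms: chlorotriethylsilane, CC[Si](Cl)(CC)CC
Why: Standard silylation of the secondary alcohol; TES is chosen because mild acid removes it later without ionising the benzylic carbon.

Step 8
Reactants: 10 {[(1S,2R)-2-(benzyloxy)-1-[3,5-bis(benzyloxy)-4-methoxyphenyl]but-3-en-1-yl]oxy}triethylsilane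
Product: 12 (3R,4S)-3-(benzyloxy)-4-[3,5-bis(benzyloxy)-4-methoxyphenyl]-4-(triethylsilyloxy)butan-1-ol, via B-alkyl-9-BBN adduct 11 (not isolated)
Conditions: 9-BBN, THF, 0 °C → rt; then 3 M NaOH, 30% H2O2, 0 °C
Reagents that add atoms: hydrogen peroxide, OO
Why: Anti-Markovnikov hydroboration of the terminal alkene with the bulky borane and oxidation of the C–B bond gives the primary alcohol; no stereocentre is formed or touched.

Step 9
Reactants: 12 (3R,4S)-3-(benzyloxy)-4-[3,5-bis(benzyloxy)-4-methoxyphenyl]-4-(triethylsilyloxy)butan-1-ol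
Product: 13 (3R,4S)-3-(benzyloxy)-4-[3,5-bis(benzyloxy)-4-methoxyphenyl]-4-(triethylsilyloxy)butanal
Conditions: Dess–Martin periodinane, NaHCO3, CH2Cl2, 0 °C → rt
Reagents that add atoms: none
Why: Dess–Martin oxidation of the primary alcohol under buffered, non-basic conditions, which spares the TES ether and avoids β-elimination of the benzyloxy group.

Step 10
Reactants: 13 (3R,4S)-3-(benzyloxy)-4-[3,5-bis(benzyloxy)-4-methoxyphenyl]-4-(triethylsilyloxy)butanal
Product: 14 {[(1S,2R)-2-(benzyloxy)-1-[3,5-bis(benzyloxy)-4-methoxyphenyl]pent-4-yn-1-yl]oxy}triethylsilane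
Conditions: dimethyl (1-diazo-2-oxopropyl)phosphonate, K2CO3, MeOH/THF, 0 °C → rt
Reagents that add atoms: dimethyl (1-diazo-2-oxopropyl)phosphonate, CC(=O)C(=[N+]=[N-])P(=O)(OC)OC
Why: Ohira–Bestmann (Seyferth–Gilbert) homologation turns the aldehyde into the terminal alkyne with one added carbon under mild carbonate conditions.

Step 11
Reactants: 14 {[(1S,2R)-2-(benzyloxy)-1-[3,5-bis(benzyloxy)-4-methoxyphenyl]pent-4-yn-1-yl]oxy}triethylsilane
Product: 17 {[(4R,5S)-4-(benzyloxy)-5-[3,5-bis(benzyloxy)-4-methoxyphenyl]-5-(triethylsilyloxy)pent-1-yn-1-yl]oxy}triisopropylsilane, via lithium acetylide 15 (not isolated), via lithium ynolate 16 (not isolated)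
Conditions: n-BuLi, THF, −78 °C; LiOOt-Bu (from t-BuOOH and LiN(SiMe3)2), −78 → 0 °C; TIPSOTf, −78 → 0 °C
Reagents that add atoms: tert-butyl hydroperoxide (as its lithium salt), CC(C)(C)OO; triisopropylsilyl trifluoromethanesulfonate, CC(C)[Si](OS(=O)(=O)C(F)(F)F)(C(C)C)C(C)C
Why: Oxidation of a lithium acetylide by the electrophilic oxygen of lithium tert-butyl peroxide gives the ynolate, and the bulky silyl triflate silylates it on oxygen to the ynol silyl ether; the TIPS group gives the thermal and hydrolytic stability needed in the next step.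

Step 12
Reactants: 18 3-ethoxycyclobut-2-en-1-one
Product: 19 3-(benzyloxy)cyclobut-2-en-1-one
Conditions: BnOH (3 equiv), pyridinium p-toluenesulfonate (5 mol%), toluene, 50 °C, reduced pressure
Reagents that add atoms: benzyl alcohol, OCc1ccccc1
Why: Acid-catalysed addition–elimination at the β-carbon of the vinylogous ester (vinylogous transesterification), driven by removal of ethanol; the temperature is kept well below that of electrocyclic ring opening.

Step 13
Reactants: 17 {[(4R,5S)-4-(benzyloxy)-5-[3,5-bis(benzyloxy)-4-methoxyphenyl]-5-(triethylsilyloxy)pent-1-yn-1-yl]oxy}triisopropylsilane; 19 3-(benzyloxy)cyclobut-2-en-1-one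
Product: 24 5-(benzyloxy)-2-[(2R,3S)-2-(benzyloxy)-3-[3,5-bis(benzyloxy)-4-methoxyphenyl]-3-(triethylsilyloxy)propyl]-3-(triisopropylsilyloxy)phenol, via vinylketene 20 (not isolated), via 4-vinylcyclobutenone 21 (not isolated), via dienylketene 22 (not isolated), via cyclohexa-2,4-dienone 23 (not isolated)
Conditions: 19 (1.5 equiv, in portions), toluene (0.3 M), 80 → 110 °C, Ar; then n-PrNH2, rt
Reagents that add atoms: none
Why: This is a Danheiser benzannulation of a cyclobutenone with a siloxyalkyne, the known route to resorcinol monosilyl ethers, here with an oxygen on C3 of the cyclobutenone so that a 1,3,5-trioxygenated ring results. Heating opens 19 reversibly by 4π conrotation to vinylketene 20; the alkyne carbon remote from oxygen (future C4a) attacks the ketene carbonyl carbon (future C8a), and the [2+2] cycloaddition is completed by bonding of the silyloxy-bearing carbon (future C5) to the ketene α-carbon (future C6), giving 4-vinylcyclobutenone 21. 21 opens (4π) to dienylketene 22; this opening is reversible, and only the isomer with the alkoxyvinyl group cis to the ketene carbon goes on. Ring A is closed by thermal disrotatory 6π electrocyclisation of 22 (C8–C8a bond), and the cyclohexa-2,4-dienone 23 tautomerises irreversibly to phenol 24. No stereocentre is created (the sp3 ring carbon of 21 is lost again), and C2 and C3 are fully protected spectators that have no acidic hydrogen and no free heteroatom. The selectivity needed is the orientation of the [2+2] step, which is fixed by the polarity of the two partners (nucleophilic β-carbon of the ynol ether, electrophilic ketene carbon); since C6 and C8 are both CH, the same constitution would result even if the second bond formed at the vinyl terminus in a [4+2] sense. 17 has no O–H that could trap the ketene, the phenol of 24 is shielded by its ortho side chain, and any aryl ester formed from it and excess ketene is cleaved by the amine quench.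

Step 14
Reactants: 24 5-(benzyloxy)-2-[(2R,3S)-2-(benzyloxy)-3-[3,5-bis(benzyloxy)-4-methoxyphenyl]-3-(triethylsilyloxy)propyl]-3-(triisopropylsilyloxy)phenol
Product: 25 5-(benzyloxy)-2-[(2R,3S)-2-(benzyloxy)-3-[3,5-bis(benzyloxy)-4-methoxyphenyl]-3-hydroxypropyl]-3-(triisopropylsilyloxy)phenol
Conditions: pyridinium p-toluenesulfonate (0.2 equiv), MeOH/CH2Cl2, 0 °C → rt
Reagents that add atoms: none
Why: Mild acid-catalysed methanolysis removes the alkyl TES ether; the aryl TIPS ether and the benzyl ethers are stable, and the acid is too weak to ionise the benzylic carbon.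

Step 15
Reactants: 25 5-(benzyloxy)-2-[(2R,3S)-2-(benzyloxy)-3-[3,5-bis(benzyloxy)-4-methoxyphenyl]-3-hydroxypropyl]-3-(triisopropylsilyloxy)phenol
Product: 26 {[(2R,3R)-3,7-bis(benzyloxy)-2-[3,5-bis(benzyloxy)-4-methoxyphenyl]-3,4-dihydro-2H-chromen-5-yl]oxy}triisopropylsilane
Conditions: PPh3, DIAD, toluene, 0 °C → rt
Reagents that add atoms: none
Why: Intramolecular Mitsunobu etherification (6-exo-tet): the only phenol displaces the activated benzylic oxygen by SN2 with inversion, turning 2S into 2R and giving the 2,3-cis chroman; ionisation is disfavoured because the two meta-alkoxy groups of ring B withdraw inductively, the para-methoxy group is twisted out of conjugation by its two ortho neighbours, and the solvent is non-polar.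

Step 16
Reactants: 26 {[(2R,3R)-3,7-bis(benzyloxy)-2-[3,5-bis(benzyloxy)-4-methoxyphenyl]-3,4-dihydro-2H-chromen-5-yl]oxy}triisopropylsilane
Product: 27 (2R,3R)-2-(3,5-dihydroxy-4-methoxyphenyl)-5-(triisopropylsilyloxy)-3,4-dihydro-2H-chromene-3,7-diol
Conditions: H2 (1 atm), Pd(OH)2/C, EtOAc/MeOH, rt
Reagents that add atoms: none
Why: Hydrogenolysis of the three aryl benzyl ethers and the secondary alkyl benzyl ether; the aryl silyl ether is inert, and the cyclic C2–O1 bond is cleaved much more slowly than O-benzyl groups, so the reaction is stopped at the calculated uptake.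

Step 17
Reactants: 27 (2R,3R)-2-(3,5-dihydroxy-4-methoxyphenyl)-5-(triisopropylsilyloxy)-3,4-dihydro-2H-chromene-3,7-diol
Product: 28 (2R,3R)-2-[4-methoxy-3,5-bis(triisopropylsilyloxy)phenyl]-5,7-bis(triisopropylsilyloxy)-3,4-dihydro-2H-chromen-3-ol
Conditions: TIPSCl (3.6 equiv), imidazole, DMF, rt
Reagents that add atoms: chlorotriisopropylsilane, CC(C)[Si](Cl)(C(C)C)C(C)C
Why: Silyl ether formation; the bulky silyl chloride with imidazole silylates phenols readily but reacts far too slowly with the axial C3 alcohol next to the C2 aryl group, so only the C3 hydroxyl should stay free.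

Step 18
Reactants: 29 ferulic acid
Product: 31 (E)-3-[4-(tert-butyldimethylsilyloxy)-3-methoxyphenyl]prop-2-enoic acid, via bis-silylated ferulate 30 (not isolated)
Conditions: TBSCl (2.5 equiv), imidazole, DMF, rt; then AcOH/THF/H2O, rt
Reagents that add atoms: tert-butylchlorodimethylsilane, CC(C)(C)[Si](C)(C)Cl
Why: Silylation of both the phenol and the acid, followed by selective hydrolysis of the much more labile silyl ester, leaves the aryl silyl ether and the free acid.

Step 19
Reactants: 28 (2R,3R)-2-[4-methoxy-3,5-bis(triisopropylsilyloxy)phenyl]-5,7-bis(triisopropylsilyloxy)-3,4-dihydro-2H-chromen-3-ol; 31 (E)-3-[4-(tert-butyldimethylsilyloxy)-3-methoxyphenyl]prop-2-enoic acid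
Product: 32 (2R,3R)-2-[4-methoxy-3,5-bis(triisopropylsilyloxy)phenyl]-5,7-bis(triisopropylsilyloxy)-3,4-dihydro-2H-chromen-3-yl (E)-3-[4-(tert-butyldimethylsilyloxy)-3-methoxyphenyl]prop-2-enoate
Conditions: EDC·HCl, DMAP, CH2Cl2, 0 °C → rt
Reagents that add atoms: none
Why: Steglich esterification; the acylpyridinium intermediate is reactive enough for the hindered secondary alcohol, and neither C2 nor C3 is involved, so the configuration is retained.

Step 20
Reactants: 32 (2R,3R)-2-[4-methoxy-3,5-bis(triisopropylsilyloxy)phenyl]-5,7-bis(triisopropylsilyloxy)-3,4-dihydro-2H-chromen-3-yl (E)-3-[4-(tert-butyldimethylsilyloxy)-3-methoxyphenyl]prop-2-enoate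
Product: 33 4'-O-methylepigallocatechin-3-O-ferulate
Conditions: TBAF, AcOH (1:1), THF, 0 °C → rt
Reagents that add atoms: none
Why: Fluoride cleaves all five aryl silyl ethers; the acetic acid buffer keeps the phenols protonated, which protects the ester from cleavage and C2 from base-induced epimerisation (the 4'-methyl ether also blocks the para-quinone methide path to epimerisation).

## Compound list

1 | methyl 3,5-dihydroxy-4-methoxybenzoate | COC(=O)c1cc(O)c(OC)c(O)c1 | starting material
2 | methyl 3,5-bis(benzyloxy)-4-methoxybenzoate | COC(=O)c1cc(OCc2ccccc2)c(OC)c(OCc2ccccc2)c1 | intermediate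
3 | [3,5-bis(benzyloxy)-4-methoxyphenyl]methanol | OCc1cc(OCc2ccccc2)c(OC)c(OCc2ccccc2)c1 | intermediate
4 | 3,5-bis(benzyloxy)-4-methoxybenzaldehyde | O=Cc1cc(OCc2ccccc2)c(OC)c(OCc2ccccc2)c1 | intermediate
5 | benzyl propargyl ether | C#CCOCc1ccccc1 | starting material
6 | (E)-2-[3-(benzyloxy)prop-1-en-1-yl]-4,4,5,5-tetramethyl-1,3,2-dioxaborolane | CC1(C)OB(/C=C/COCc2ccccc2)OC1(C)C | intermediate
7 | (E)-2-[3-(benzyloxy)prop-2-en-1-yl]-4,4,5,5-tetramethyl-1,3,2-dioxaborolane | CC1(C)OB(C/C=C/OCc2ccccc2)OC1(C)C | intermediate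
8 | 2-{[(1S,2R)-2-(benzyloxy)-1-[3,5-bis(benzyloxy)-4-methoxyphenyl]but-3-en-1-yl]oxy}-4,4,5,5-tetramethyl-1,3,2-dioxaborolane (pinacol borate, not isolated) | C=C[C@@H](OCc1ccccc1)[C@@H](OB1OC(C)(C)C(C)(C)O1)c1cc(OCc2ccccc2)c(OC)c(OCc2ccccc2)c1 | intermediate
9 | (1S,2R)-2-(benzyloxy)-1-[3,5-bis(benzyloxy)-4-methoxyphenyl]but-3-en-1-ol | C=C[C@@H](OCc1ccccc1)[C@@H](O)c1cc(OCc2ccccc2)c(OC)c(OCc2ccccc2)c1 | intermediate
10 | {[(1S,2R)-2-(benzyloxy)-1-[3,5-bis(benzyloxy)-4-methoxyphenyl]but-3-en-1-yl]oxy}triethylsilane | C=C[C@@H](OCc1ccccc1)[C@@H](O[Si](CC)(CC)CC)c1cc(OCc2ccccc2)c(OC)c(OCc2ccccc2)c1 | intermediate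
11 | 9-[(3R,4S)-3-(benzyloxy)-4-[3,5-bis(benzyloxy)-4-methoxyphenyl]-4-(triethylsilyloxy)butyl]-9-borabicyclo[3.3.1]nonane (not isolated) | C1CCC2CCCC1B2CC[C@@H](OCc1ccccc1)[C@@H](O[Si](CC)(CC)CC)c1cc(OCc2ccccc2)c(OC)c(OCc2ccccc2)c1 | intermediate
12 | (3R,4S)-3-(benzyloxy)-4-[3,5-bis(benzyloxy)-4-methoxyphenyl]-4-(triethylsilyloxy)butan-1-ol | OCC[C@@H](OCc1ccccc1)[C@@H](O[Si](CC)(CC)CC)c1cc(OCc2ccccc2)c(OC)c(OCc2ccccc2)c1 | intermediate
13 | (3R,4S)-3-(benzyloxy)-4-[3,5-bis(benzyloxy)-4-methoxyphenyl]-4-(triethylsilyloxy)butanal | O=CC[C@@H](OCc1ccccc1)[C@@H](O[Si](CC)(CC)CC)c1cc(OCc2ccccc2)c(OC)c(OCc2ccccc2)c1 | intermediate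
14 | {[(1S,2R)-2-(benzyloxy)-1-[3,5-bis(benzyloxy)-4-methoxyphenyl]pent-4-yn-1-yl]oxy}triethylsilane | C#CC[C@@H](OCc1ccccc1)[C@@H](O[Si](CC)(CC)CC)c1cc(OCc2ccccc2)c(OC)c(OCc2ccccc2)c1 | intermediate
15 | lithium acetylide of 14 (not isolated) | [Li]C#CC[C@@H](OCc1ccccc1)[C@@H](O[Si](CC)(CC)CC)c1cc(OCc2ccccc2)c(OC)c(OCc2ccccc2)c1 | intermediate
16 | lithium (4R,5S)-4-(benzyloxy)-5-[3,5-bis(benzyloxy)-4-methoxyphenyl]-5-(triethylsilyloxy)pent-1-yn-1-olate (not isolated) | [Li]OC#CC[C@@H](OCc1ccccc1)[C@@H](O[Si](CC)(CC)CC)c1cc(OCc2ccccc2)c(OC)c(OCc2ccccc2)c1 | intermediate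
17 | {[(4R,5S)-4-(benzyloxy)-5-[3,5-bis(benzyloxy)-4-methoxyphenyl]-5-(triethylsilyloxy)pent-1-yn-1-yl]oxy}triisopropylsilane | CC(C)[Si](OC#CC[C@@H](OCc1ccccc1)[C@@H](O[Si](CC)(CC)CC)c1cc(OCc2ccccc2)c(OC)c(OCc2ccccc2)c1)(C(C)C)C(C)C | intermediate
18 | 3-ethoxycyclobut-2-en-1-one | CCOC1=CC(=O)C1 | starting material
19 | 3-(benzyloxy)cyclobut-2-en-1-one | O=C1C=C(OCc2ccccc2)C1 | intermediate
20 | 3-(benzyloxy)buta-1,3-dien-1-one (vinylketene, not isolated) | C=C(OCc1ccccc1)C=C=O | intermediate
21 | 4-[1-(benzyloxy)ethenyl]-2-[(2R,3S)-2-(benzyloxy)-3-[3,5-bis(benzyloxy)-4-methoxyphenyl]-3-(triethylsilyloxy)propyl]-3-(triisopropylsilyloxy)cyclobut-2-en-1-one (mixture of epimers at the ring sp3 carbon, not isolated) | C=C(OCc1ccccc1)C1C(=O)C(C[C@@H](OCc2ccccc2)[C@@H](O[Si](CC)(CC)CC)c2cc(OCc3ccccc3)c(OC)c(OCc3ccccc3)c2)=C1O[Si](C(C)C)(C(C)C)C(C)C | intermediate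
22 | (3E)-5-(benzyloxy)-2-[(2R,3S)-2-(benzyloxy)-3-[3,5-bis(benzyloxy)-4-methoxyphenyl]-3-(triethylsilyloxy)propyl]-3-(triisopropylsilyloxy)hexa-1,3,5-trien-1-one (dienylketene, not isolated) | O=C=C(C[C@@H](OCc1ccccc1)[C@@H](O[Si](CC)(CC)CC)c1cc(OCc2ccccc2)c(OC)c(OCc2ccccc2)c1)/C(O[Si](C(C)C)(C(C)C)C(C)C)=C\C(=C)OCc1ccccc1 | intermediate
23 | 5-(benzyloxy)-2-[(2R,3S)-2-(benzyloxy)-3-[3,5-bis(benzyloxy)-4-methoxyphenyl]-3-(triethylsilyloxy)propyl]-3-(triisopropylsilyloxy)cyclohexa-2,4-dien-1-one (not isolated) | O=C1CC(OCc2ccccc2)=CC(O[Si](C(C)C)(C(C)C)C(C)C)=C1C[C@@H](OCc1ccccc1)[C@@H](O[Si](CC)(CC)CC)c1cc(OCc2ccccc2)c(OC)c(OCc2ccccc2)c1 | intermediate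
24 | 5-(benzyloxy)-2-[(2R,3S)-2-(benzyloxy)-3-[3,5-bis(benzyloxy)-4-methoxyphenyl]-3-(triethylsilyloxy)propyl]-3-(triisopropylsilyloxy)phenol | CC(C)[Si](Oc1cc(OCc2ccccc2)cc(O)c1C[C@@H](OCc1ccccc1)[C@@H](O[Si](CC)(CC)CC)c1cc(OCc2ccccc2)c(OC)c(OCc2ccccc2)c1)(C(C)C)C(C)C | intermediate
25 | 5-(benzyloxy)-2-[(2R,3S)-2-(benzyloxy)-3-[3,5-bis(benzyloxy)-4-methoxyphenyl]-3-hydroxypropyl]-3-(triisopropylsilyloxy)phenol | CC(C)[Si](Oc1cc(OCc2ccccc2)cc(O)c1C[C@@H](OCc1ccccc1)[C@@H](O)c1cc(OCc2ccccc2)c(OC)c(OCc2ccccc2)c1)(C(C)C)C(C)C | intermediate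
26 | {[(2R,3R)-3,7-bis(benzyloxy)-2-[3,5-bis(benzyloxy)-4-methoxyphenyl]-3,4-dihydro-2H-chromen-5-yl]oxy}triisopropylsilane | C(c1ccccc1)O[C@@H]1Cc2c(O[Si](C(C)C)(C(C)C)C(C)C)cc(OCc3ccccc3)cc2O[C@@H]1c1cc(OCc2ccccc2)c(OC)c(OCc2ccccc2)c1 | intermediate
27 | (2R,3R)-2-(3,5-dihydroxy-4-methoxyphenyl)-5-(triisopropylsilyloxy)-3,4-dihydro-2H-chromene-3,7-diol | O[C@@H]1Cc2c(O[Si](C(C)C)(C(C)C)C(C)C)cc(O)cc2O[C@@H]1c1cc(O)c(OC)c(O)c1 | intermediate
28 | (2R,3R)-2-[4-methoxy-3,5-bis(triisopropylsilyloxy)phenyl]-5,7-bis(triisopropylsilyloxy)-3,4-dihydro-2H-chromen-3-ol | O[C@@H]1Cc2c(O[Si](C(C)C)(C(C)C)C(C)C)cc(O[Si](C(C)C)(C(C)C)C(C)C)cc2O[C@@H]1c1cc(O[Si](C(C)C)(C(C)C)C(C)C)c(OC)c(O[Si](C(C)C)(C(C)C)C(C)C)c1 | intermediate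
29 | ferulic acid | COc1cc(/C=C/C(=O)O)ccc1O | starting material
30 | tert-butyldimethylsilyl (E)-3-[4-(tert-butyldimethylsilyloxy)-3-methoxyphenyl]prop-2-enoate (not isolated) | COc1cc(/C=C/C(=O)O[Si](C)(C)C(C)(C)C)ccc1O[Si](C)(C)C(C)(C)C | intermediate
31 | (E)-3-[4-(tert-butyldimethylsilyloxy)-3-methoxyphenyl]prop-2-enoic acid | COc1cc(/C=C/C(=O)O)ccc1O[Si](C)(C)C(C)(C)C | intermediate
32 | (2R,3R)-2-[4-methoxy-3,5-bis(triisopropylsilyloxy)phenyl]-5,7-bis(triisopropylsilyloxy)-3,4-dihydro-2H-chromen-3-yl (E)-3-[4-(tert-butyldimethylsilyloxy)-3-methoxyphenyl]prop-2-enoate | COc1cc(/C=C/C(=O)O[C@@H]2Cc3c(O[Si](C(C)C)(C(C)C)C(C)C)cc(O[Si](C(C)C)(C(C)C)C(C)C)cc3O[C@@H]2c2cc(O[Si](C(C)C)(C(C)C)C(C)C)c(OC)c(O[Si](C(C)C)(C(C)C)C(C)C)c2)ccc1O[Si](C)(C)C(C)(C)C | intermediate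
33 | 4'-O-methylepigallocatechin-3-O-ferulate, (2R,3R)-2-(3,5-dihydroxy-4-methoxyphenyl)-5,7-dihydroxy-3,4-dihydro-2H-chromen-3-yl (E)-3-(4-hydroxy-3-methoxyphenyl)prop-2-enoate | COc1cc(/C=C/C(=O)O[C@@H]2Cc3c(O)cc(O)cc3O[C@@H]2c2cc(O)c(OC)c(O)c2)ccc1O | target

## Step count and least certain steps

Total: 20 steps. Longest linear sequence: 16 steps from 1 (steps 1–3, 6–11, 13–17, 19, 20). The side branches are steps 4–5 (boronate 7), step 12 (cyclobutenone 19) and step 18 (acid 31).

**Step 13 (key step).** The enol ether oxygen stabilises cyclobutenone 19, so its ring opening may need a temperature at which siloxyalkyne 17 starts to rearrange by 1,3-silyl shift to a silylketene. The phenol of 24 may also be acylated by excess ketene faster than the amine quench can make good. Fallback, setting out from 17 and coming back at 24: the same vinylketene 20 is generated at or below room temperature by 1,4-dehydrochlorination. Ethyl but-2-ynoate and benzyl alcohol with catalytic PMe3 give ethyl (E)-3-(benzyloxy)but-2-enoate F1. LiOH gives (E)-3-(benzyloxy)but-2-enoic acid F2, and oxalyl chloride gives (E)-3-(benzyloxy)but-2-enoyl chloride F3. Slow addition of F3 to 17 and Et3N in toluene at 0 °C → rt should give 21 without any thermal opening of a cyclobutenone. Brief heating to 80 °C, after the alkyne has been consumed, then takes 21 through 22 and 23 to 24.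

**Step 12.** Instead of exchange at the β-carbon, the alcohol may attack the strained carbonyl and cleave the ring in a retro-Claisen sense to acetoacetate derivatives. Fallback, setting out from 18 and coming back at 19: cold dilute aqueous HCl hydrolyses 18 to cyclobutane-1,3-dione F4 (an acidic enol), which is O-benzylated under Mitsunobu conditions (BnOH, PPh3, DIAD, THF, 0 °C). In that reaction the enol is the acidic partner, and alkylation on oxygen gives 19.

**Step 11.** Oxygen transfer to the acetylide may stay incomplete, and the ynol silyl ether may be lost by C-silylation or by hydrolysis during isolation. Fallback, setting out from 13 and coming back at 16 and then 17, by ester homologation instead of alkyne oxidation. Pinnick oxidation (NaClO2, NaH2PO4, 2-methylbut-2-ene) gives (3R,4S)-3-(benzyloxy)-4-[3,5-bis(benzyloxy)-4-methoxyphenyl]-4-(triethylsilyloxy)butanoic acid F5, and Me3SiCHN2 gives its methyl ester F6. Kowalski homologation (CH2Br2 and lithium 2,2,6,6-tetramethylpiperidide at −78 °C, then n-BuLi with warming) passes through the lithium enolate of the dibromoketone (4R,5S)-4-(benzyloxy)-5-[3,5-bis(benzyloxy)-4-methoxyphenyl]-1,1-dibromo-5-(triethylsilyloxy)pentan-2-one F7 to ynolate 16, which TIPSOTf silylates to 17. This is kept as the second choice because base can eliminate the β-benzyloxy group of F6.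

**Step 15.** The activated benzylic alcohol may ionise before the phenol displaces it. That would lose the inversion (giving the 2,3-trans isomer) or lead to elimination toward C3. Fallback, setting out from 25 and coming back at 26, by reductive etherification instead of displacement. MnO2 oxidises the benzylic alcohol to (R)-2-(benzyloxy)-3-[4-(benzyloxy)-2-hydroxy-6-(triisopropylsilyloxy)phenyl]-1-[3,5-bis(benzyloxy)-4-methoxyphenyl]propan-1-one F8, which is in equilibrium with its cyclic hemiketal. Et3SiH and BF3·OEt2 in CH2Cl2 at −78 °C reduce the cyclic oxocarbenium ion. The C3 benzyloxy group is expected to sit pseudoaxial to avoid allylic strain with the C2 aryl group, and hydride should enter trans to it. C2 is thereby set afresh from C3, and the cis chroman 26 is expected.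

**Step 6.** Partial E-to-Z isomerisation of 7, or an uncatalysed background reaction, would erode the anti selectivity, and the facial selectivity rests on the assumed sense of the catalyst. Fallback, setting out from 3 and coming back at 10, by iridium-catalysed transfer-hydrogenative anti-(acyloxy)allylation instead of allylboration. The allyl donor prop-2-ene-1,1-diyl dibenzoate F9 is made from acrolein and benzoic anhydride. It is coupled with alcohol 3 using [Ir(cod)Cl]2, 5,5'-bis(diphenylphosphino)-4,4'-bi-1,3-benzodioxole (the enantiomer that leads to the 1S,2R product), 4-cyano-3-nitrobenzoic acid and K3PO4 in THF, to give (1S,2R)-1-[3,5-bis(benzyloxy)-4-methoxyphenyl]-1-hydroxybut-3-en-2-yl benzoate F10. TESCl and imidazole give (1S,2R)-1-[3,5-bis(benzyloxy)-4-methoxyphenyl]-1-(triethylsilyloxy)but-3-en-2-yl benzoate F11. i-Bu2AlH at −78 °C removes the benzoate to give (1S,2R)-1-[3,5-bis(benzyloxy)-4-methoxyphenyl]-1-(triethylsilyloxy)but-3-en-2-ol F12. Benzylation under neutral conditions (2-benzyloxy-1-methylpyridinium triflate, MgO, PhCF3, 85 °C) avoids silyl migration and gives 10.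

## Further compounds

F1 | step 13 | ethyl (E)-3-(benzyloxy)but-2-enoate | CCOC(=O)/C=C(\C)OCc1ccccc1
F2 | step 13 | (E)-3-(benzyloxy)but-2-enoic acid | OC(=O)/C=C(\C)OCc1ccccc1
F3 | step 13 | (E)-3-(benzyloxy)but-2-enoyl chloride | ClC(=O)/C=C(\C)OCc1ccccc1
F4 | step 12 | cyclobutane-1,3-dione | O=C1CC(=O)C1
F5 | step 11 | (3R,4S)-3-(benzyloxy)-4-[3,5-bis(benzyloxy)-4-methoxyphenyl]-4-(triethylsilyloxy)butanoic acid | OC(=O)C[C@@H](OCc1ccccc1)[C@@H](O[Si](CC)(CC)CC)c1cc(OCc2ccccc2)c(OC)c(OCc2ccccc2)c1
F6 | step 11 | methyl (3R,4S)-3-(benzyloxy)-4-[3,5-bis(benzyloxy)-4-methoxyphenyl]-4-(triethylsilyloxy)butanoate | COC(=O)C[C@@H](OCc1ccccc1)[C@@H](O[Si](CC)(CC)CC)c1cc(OCc2ccccc2)c(OC)c(OCc2ccccc2)c1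
F7 | step 11 | (4R,5S)-4-(benzyloxy)-5-[3,5-bis(benzyloxy)-4-methoxyphenyl]-1,1-dibromo-5-(triethylsilyloxy)pentan-2-one | BrC(Br)C(=O)C[C@@H](OCc1ccccc1)[C@@H](O[Si](CC)(CC)CC)c1cc(OCc2ccccc2)c(OC)c(OCc2ccccc2)c1
F8 | step 15 | (R)-2-(benzyloxy)-3-[4-(benzyloxy)-2-hydroxy-6-(triisopropylsilyloxy)phenyl]-1-[3,5-bis(benzyloxy)-4-methoxyphenyl]propan-1-one | CC(C)[Si](Oc1cc(OCc2ccccc2)cc(O)c1C[C@@H](OCc1ccccc1)C(=O)c1cc(OCc2ccccc2)c(OC)c(OCc2ccccc2)c1)(C(C)C)C(C)C
F9 | step 6 | prop-2-ene-1,1-diyl dibenzoate | C=CC(OC(=O)c1ccccc1)OC(=O)c1ccccc1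
F10 | step 6 | (1S,2R)-1-[3,5-bis(benzyloxy)-4-methoxyphenyl]-1-hydroxybut-3-en-2-yl benzoate | C=C[C@@H](OC(=O)c1ccccc1)[C@@H](O)c1cc(OCc2ccccc2)c(OC)c(OCc2ccccc2)c1
F11 | step 6 | (1S,2R)-1-[3,5-bis(benzyloxy)-4-methoxyphenyl]-1-(triethylsilyloxy)but-3-en-2-yl benzoate | C=C[C@@H](OC(=O)c1ccccc1)[C@@H](O[Si](CC)(CC)CC)c1cc(OCc2ccccc2)c(OC)c(OCc2ccccc2)c1
F12 | step 6 | (1S,2R)-1-[3,5-bis(benzyloxy)-4-methoxyphenyl]-1-(triethylsilyloxy)but-3-en-2-ol | C=C[C@@H](O)[C@@H](O[Si](CC)(CC)CC)c1cc(OCc2ccccc2)c(OC)c(OCc2ccccc2)c1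
A1 | alternative 1 | (2R,3R)-5,7-bis(tert-butyldimethylsilyloxy)-2-[3,5-bis(tert-butyldimethylsilyloxy)-4-methoxyphenyl]-3,4-dihydro-2H-chromen-3-ol | O[C@@H]1Cc2c(O[Si](C)(C)C(C)(C)C)cc(O[Si](C)(C)C(C)(C)C)cc2O[C@@H]1c1cc(O[Si](C)(C)C(C)(C)C)c(OC)c(O[Si](C)(C)C(C)(C)C)c1
A2 | alternative 1 | (R)-2-{(R)-[3,5-bis(tert-butyldimethylsilyloxy)phenoxy][3,5-bis(tert-butyldimethylsilyloxy)-4-methoxyphenyl]methyl}oxirane | C1O[C@H]1[C@H](Oc1cc(O[Si](C)(C)C(C)(C)C)cc(O[Si](C)(C)C(C)(C)C)c1)c1cc(O[Si](C)(C)C(C)(C)C)c(OC)c(O[Si](C)(C)C(C)(C)C)c1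
A3 | alternative 2 | racemic 5,7-bis(benzyloxy)-2-[3,5-bis(benzyloxy)-4-methoxyphenyl]-2H-chromene | COc1c(OCc2ccccc2)cc(C2C=Cc3c(OCc4ccccc4)cc(OCc4ccccc4)cc3O2)cc1OCc1ccccc1
A4 | alternative 2 | 3,5-bis(benzyloxy)-2-(trimethylsilyl)phenyl trifluoromethanesulfonate | C[Si](C)(C)c1c(OCc2ccccc2)cc(OCc2ccccc2)cc1OS(=O)(=O)C(F)(F)F
A5 | alternative 2 | (E)-3-[3,5-bis(benzyloxy)-4-methoxyphenyl]prop-2-enal | COc1c(OCc2ccccc2)cc(/C=C/C=O)cc1OCc1ccccc1
A6 | alternative 3 | 2-[(2S,3R)-5,7-bis(benzyloxy)-2-[3,5-bis(benzyloxy)-4-methoxyphenyl]-3,4-dihydro-2H-chromen-3-yl]-4,4,5,5-tetramethyl-1,3,2-dioxaborolane (2,3-cis) | CC1(C)OB(OC1(C)C)[C@@H]1Cc2c(OCc3ccccc3)cc(OCc3ccccc3)cc2O[C@@H]1c1cc(OCc2ccccc2)c(OC)c(OCc2ccccc2)c1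
A7 | alternative 3 | 3,5-bis(benzyloxy)-2-(hydroxymethyl)phenol | OCc1c(O)cc(OCc2ccccc2)cc1OCc1ccccc1
A8 | alternative 3 | (Z)-2-{2-[3,5-bis(benzyloxy)-4-methoxyphenyl]ethenyl}-4,4,5,5-tetramethyl-1,3,2-dioxaborolane | CC1(C)OB(/C=C\c2cc(OCc3ccccc3)c(OC)c(OCc3ccccc3)c2)OC1(C)C
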